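The readings are simulated from invented constants; scatter was added.

At early times product appears more slowly than the solid substrate leaves: in the north run, the flask I am asked about, product stands at 4.70 mM at 4.00 h, against 10.3 mM of solid gone. I count in concentrations, not percent. The south-east run has lost 9.04 mM at 3.00 h and 12.2 mM at 5.00 h, so the north figure lies between them, although the north charge is larger.

| flask | solid substrate | gas phase | free catalyst | impurity | remark | time |
|---|---|---|---|---|---|---|
| north | 0.10 M | 4.7 mM (held) | 10 mM | 7.9 mM | the very flask that is asked about, followed so far |  |
| south-east | 0.067 M | 4.7 mM (held) | 10 mM | 7.9 mM | run made earlier |  |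
| flask | 0.10 M | 4.7 mM (held) | 10 mM | 7.9 mM |  | 20 h |

- north (time / h: product / %, solid substrate / %): 0.200: 0.4, 100.5; 0.667: 3.3, 97.8; 1.00: 1.1, 96.7; 1.50: 1.2, 94.0; 2.50: 1.6, 90.2; 3.00: 2.4, 90.8; 4.00: 4.7, 89.7
- south-east (time / h: product / %, solid substrate / %): 0.417: 0, 95.1; 1.33: 0.7, 93.0; 2.50: 3.5, 87.9; 3.00: 3.5, 86.5; 5.00: 9.0, 81.8; 6.00: 12.0, 78.2; 8.00: 13.6, 74.8

(each reading ± 1 percentage point)

- solid, in amounts per volume of the solution: solid substrate
- the earlier runs were read with a standard deviation of 1 percentage point
- at the start none of the gas phase is in solution
- at the start none of the solid substrate is in solution

- the product standing at 20 h, as a percentage of the solid substrate charged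
- the change that raises the amount of product at 20 h, in percent of the solid substrate charged most ("none" if none brings more than 2 percentage points) (Tuesday's / Thursday's / Sunday's / Wednesday's / none)
- amount of product at 20 h, in percent of the solid substrate charged, after Wednesday's

- Tuesday's: doubling the amount of free catalyst, all else as stated
- Thursday's: doubling the dissolution coefficient of the solid substrate, all else as stated
- Sunday's: doubling the saturation concentration of gas phase, all else as stated
- Wednesday's: doubling the transfer coefficient of the gas phase, all else as stated

The quantity I carry is the throughput, 1.60 mM h⁻¹, the concentration of solid substrate leaving per hour once what has left but is not yet product holds level. I read it from the solid in the south-east run between 2.50 h and 8.00 h. Product over the same window gives a second pace, 1.23 mM h⁻¹. Starting from the 9.11 mM of product in the south-east run at 8.00 h, and carrying these concentrations over to the asked flask, the product pace reaches 23.9 mM at 20 h and the throughput reaches 28.3 mM.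

They part, so one cheats. Between those readings the gap between solid lost and product grew from 5.76 mM to 7.77 mM, and that growth is the difference between the two paces. The product pace therefore reads low while the gap fills. Once the gap holds level, as an intermediate does in a steady state, product must follow the solid. For the asked flask I commit to 28.3% of the charge.

The forecast says 26%, lower than my figure, with Tuesday's as the best change and 29% after Wednesday's. Its ground is a product pace “similar in both runs, so the solid load hardly matters”.

The asked flask gives 28.6%, and 32.9% after Wednesday's, and Tuesday's is best, as forecast, worth 23 percentage points.

    gas phase ⇌ dissolved gas, rate k1*(csat - [dissolved gas]) (kL = 2.50 × 10⁻⁴ s⁻¹)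
    starting material + dissolved gas + free catalyst → free catalyst + product (k = 7.90 L² mol⁻² s⁻¹)
    solid substrate ⇌ starting material, rate k3*(cs3 - [starting material]) while solid is left; crystals form when [starting material] > cs3 (solubility = 14.0 mM, k = 8.10 × 10⁻⁵ s⁻¹)
    free catalyst + impurity → spent catalyst (k = 0.0710 L mol⁻¹ s⁻¹)

In the asked flask the gap is starting material, 8.69% of the solid charged at 20 h. From the 13.2% of product that this flask holds at 10.0 h, the throughput gives 29.2% at 20 h.

The neighbour charged with 0.0060 M of free catalyst has 7.9 mM of impurity against it. Scaling the throughput by the surplus of catalyst over impurity, 2.10 mM in the asked flask and −1.90 mM in that neighbour, gives the neighbour −1.44 mM h⁻¹, a figure below zero that I read as no lasting throughput. That neighbour computes to 1.96% product, with free catalyst at 0% and 24% of its impurity left.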